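The numbers in the tables are calculated with constants of no real substance, noise included.

Late in the runs so far the electrophile has not gone: at 4.00 h delta still holds 40.8 % of its charge and eta 25.2 %, and eta had more free base.

| setting | delta | eta | summer | winter |
|---|---|---|---|---|
| electrophile | 0.20 M (fed, over 40 min) | 0.20 M (fed, over 40 min) | 0.20 M (fed, over 40 min) | 0.20 M (fed, over 40 min) |
| free base | 0.067 M | 0.13 M | 0.100 M | 0.200 M |
| protonated nucleophile | 0.30 M | 0.30 M | 0.300 M | 0.300 M |
| remark | run made earlier | run made earlier |  |  |
| time |  |  | 4.0 h | 4.0 h |

| run | time / h | electrophile / % | target / % |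
|---|---|---|---|
| delta | 0.333 | 44.4 | 1.6 |
| delta | 0.500 | 62.5 | 4.1 |
| delta | 0.667 | 78.6 | 5.4 |
| delta | 1.00 | 65.0 | 4.1 |
| delta | 1.50 | 53.3 | 2.5 |
| delta | 2.50 | 44.2 | 0.4 |
| delta | 4.00 | 40.8 | 0.9 |
| eta | 0.200 | 27.5 | 2.1 |
| eta | 0.667 | 71.2 | 8.2 |
| eta | 1.00 | 54.9 | 7.5 |
| eta | 1.50 | 40.4 | 4.9 |
| eta | 2.50 | 29.8 | 3.8 |
| eta | 3.00 | 27.6 | 2.9 |
| eta | 4.00 | 25.2 | 1.1 |

(readings scatter by 0.5 percentage points)

- part of the electrophile that has reacted at the end, summer
- part of the electrophile that has reacted at the end, winter
- what raising the concentration of free base from its lowest to its highest value here does to the part of the electrophile that has reacted (changes below 5 percentage points count as none) (it rises / it falls / no change)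

- the numbers in the tables scatter with a standard deviation of 0.5 percentage points
- what has gone from electrophile into another species counts as reacted, even if it can come back
- percentages count the whole charge, also what has not yet gone in

Is the free base simply used up one for one? No. By that reading delta has reacted 59.2 % of its charge, with free base worth 33.5 % of that charge.

Then what do you read? I take the share reacted over the share left, at the last reading, and divide by the equivalents of free base to electrophile charged. Delta gives 4.33 and eta 4.57, although eta had twice the free base. Their mean is 4.45: the reacted-to-left ratio per equivalent, a reading for 4.00 h, with this feed and these charges of electrophile and protonated nucleophile.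

Why the last reading and not an end state? Delta is still falling, from 44.2 % at 2.50 h. But both runs and both new flasks share the feed time and the last reading time, so the comparison needs no finished end.

So what do you commit to? Summer, at 0.500 equivalents, has a ratio of 2.22, so 68.9 % reacted. Winter has a ratio of 4.45, so 81.7 %.

Where is that weakest? In winter: 1.00 equivalents lies beyond eta's 0.650.

The forecast, reading a plateau where I read the last point, says 69 % and 81.5 %, and of the trend it rises. Its ground: “This looks like a reversible sink rather than stoichiometric consumption.”

The flask gives 68.1 % for summer and 85.9 % for winter; it rises, by 18 percentage points. Summer left until 40.0 h reaches 80.9 % reacted, so the ratio belongs to 4.0 h, not to an end state. Put back through the rule, summer's result gives 4.27 per equivalent, beside my 4.45, and winter's gives 6.11, which is higher.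

    acid set free + free base ⇌ salt of the base, settled at all times (K = 7300 L mol⁻¹)
    electrophile + target → side product (k = 0.330 L mol⁻¹ min⁻¹)
    electrophile + nucleophile → acid set free + target (k = 0.210 L mol⁻¹ min⁻¹)
    nucleophile + acid set free ⇌ protonated nucleophile, settled at all times (K = 33000 L mol⁻¹)
    electrophile ⇌ dormant form (K = 0.580, k = 0.00560 min⁻¹)
    acid set free → by-product carried off (k = 0.00190 min⁻¹)

A second flask: summer with the electrophile cut to 0.080 M, so 1.25 equiv of free base. Both runs had 0.20 M of electrophile, so this stretches the rule; it gives a ratio of 5.56, so 84.8 % reacted, and the flask computes 85.0 %.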